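**Plan**

- Retrosynthesis: after the C5 methyl ether and the C3' MOM ether are put back, ring C is cut at O1–C8a and C4–C4a. This gives 3,5-dimethoxybenzyne and a (3S)-3-aryl-3-hydroxy Weinreb amide. The amide is cut at C2–C3 (aldol) and ring B at C2'–C1'' (geranylation of isovanillin).
- Enabling feature: ring C meets ring A at the neighbouring carbons C8a (bearing O1) and C4a (bearing the C4 carbonyl), and the other neighbour of C4a carries the C5 oxygen. An aryne flanked by an alkoxy group takes a nucleophile at its remote carbon and an electrophile at the carbon next to the alkoxy group, which is this pattern.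
- Forward order: ring B is completed first (geranylation, aldol, oxidation, asymmetric reduction), the silyl triflate is made from 3,5-dimethoxyphenol, ring C is closed last by the aryne annulation, and two deprotections finish the synthesis.
- Stereochemistry: C2 is the only stereocentre. It is set as S by asymmetric transfer hydrogenation in step 6 and its C–O bond is not broken afterwards. The E alkene comes from geranyl bromide.
- The acyl acceptor is a Weinreb amide, so the new ketone stays masked as a tetrahedral adduct until work-up and C2 is protected from base-induced ring opening.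

Key step: step 10

Remark: the stereodescriptor in the SMILES is read as 2S; "geranyl" means (2E)-3,7-dimethylocta-2,6-dien-1-yl throughout, and the counter-ion of the anionic intermediates of step 10 is written as sodium although exchange with caesium in the flask is likely.

**Route**

Step 1
Reactants: 1 isovanillin (3-hydroxy-4-methoxybenzaldehyde)
Product: 2 4-methoxy-3-(methoxymethoxy)benzaldehyde
Conditions: MOMCl (1.5 equiv), i-Pr2NEt (2 equiv), CH2Cl2, 0 °C → rt
Reagents that add atoms: chloromethyl methyl ether (MOMCl), COCCl
Why: Amine-mediated O-alkylation of the phenol (MOM ether formation) is routine and installs the ortho-directing group needed in step 3.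

Step 2
Reactants: 2 4-methoxy-3-(methoxymethoxy)benzaldehyde
Product: 3 4-(dimethoxymethyl)-1-methoxy-2-(methoxymethoxy)benzene
Conditions: HC(OMe)3 (3 equiv), pyridinium p-toluenesulfonate (5 mol %), MeOH, rt; Et3N quench
Reagents that add atoms: trimethyl orthoformate, COC(OC)OC; methanol, CO
Why: Acid-catalysed acetalisation driven by the orthoformate masks the aldehyde against n-BuLi and turns it into a second coordinating group next to C2, while the weak acid at room temperature should leave the MOM acetal intact.

Step 3
Reactants: 3 4-(dimethoxymethyl)-1-methoxy-2-(methoxymethoxy)benzene; 4 geranyl bromide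
Product: 8 2-geranyl-4-methoxy-3-(methoxymethoxy)benzaldehyde, via aryllithium 5 (not isolated), via arylcopper 6 (not isolated), via geranylated dimethyl acetal 7 (not isolated)
Conditions: n-BuLi (1.2 equiv), THF, 0 °C; CuBr·SMe2 (1.2 equiv), −78 → −40 °C; 4 (1.3 equiv), −78 °C → rt; then 1 M HCl, THF, rt, 30 min
Reagents that add atoms: water, O
Why: Directed ortho-metalation occurs at the position flanked by the MOM ether and the acetal, the derived arylcopper displaces the allylic bromide at its primary carbon with retention of the E double bond (copper-mediated SN2 allylic substitution), and brief aqueous acid hydrolyses the dimethyl acetal much faster than the aryl MOM ether.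

Step 4
Reactants: 8 2-geranyl-4-methoxy-3-(methoxymethoxy)benzaldehyde; 9 N-methoxy-N-methylacetamide
Product: 11 rac-3-[2-geranyl-4-methoxy-3-(methoxymethoxy)phenyl]-3-hydroxy-N-methoxy-N-methylpropanamide, via lithium enolate 10 (not isolated)
Conditions: LiN(i-Pr)2 (1.15 equiv), 9 (1.2 equiv), THF, −78 °C; then 8, −78 °C; sat. aq. NH4Cl
Reagents that add atoms: none
Why: Aldol addition of the preformed lithium amide enolate to a non-enolisable aldehyde is fast at −78 °C and gives the Weinreb amide directly, the racemic carbinol being corrected by the following oxidation and reduction.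

Step 5
Reactants: 11 rac-3-[2-geranyl-4-methoxy-3-(methoxymethoxy)phenyl]-3-hydroxy-N-methoxy-N-methylpropanamide
Product: 12 3-[2-geranyl-4-methoxy-3-(methoxymethoxy)phenyl]-N-methoxy-N-methyl-3-oxopropanamide
Conditions: Dess–Martin periodinane (1.3 equiv), CH2Cl2, 0 °C → rt
Reagents that add atoms: none
Why: Dess–Martin oxidation converts the benzylic secondary alcohol into the ketone under near-neutral conditions that spare the MOM acetal and both trisubstituted alkenes.

Step 6
Reactants: 12 3-[2-geranyl-4-methoxy-3-(methoxymethoxy)phenyl]-N-methoxy-N-methyl-3-oxopropanamide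
Product: 13 (3S)-3-[2-geranyl-4-methoxy-3-(methoxymethoxy)phenyl]-3-hydroxy-N-methoxy-N-methylpropanamide
Conditions: RuCl(p-cymene)[(S,S)-TsDPEN] (2 mol %), HCO2H/Et3N (5:2), DMF, 30 °C
Reagents that add atoms: none
Why: Noyori–Ikariya asymmetric transfer hydrogenation of an aryl ketone, in which the (S,S)-TsDPEN ruthenium hydride attacks the carbonyl face that places the aryl group against the arene ligand (the sense that turns acetophenone into (S)-1-phenylethanol) and so sets the S carbinol centre, while the formate system leaves alkenes untouched.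

Step 7
Reactants: 14 3,5-dimethoxyphenol
Product: 15 3,5-dimethoxyphenyl N-isopropylcarbamate
Conditions: i-PrNCO (1.5 equiv), Et3N (0.2 equiv), CH2Cl2, rt
Reagents that add atoms: isopropyl isocyanate, CC(C)N=C=O
Why: Amine-catalysed addition of the phenol to the isocyanate (carbamoylation) gives a strong ortho-directing group that can later be removed under mild base.

Step 8
Reactants: 15 3,5-dimethoxyphenyl N-isopropylcarbamate
Product: 19 3,5-dimethoxy-2-(trimethylsilyl)phenyl N-isopropylcarbamate, via N-silyl carbamate 16 (not isolated), via aryllithium 17 (not isolated), via N-silyl C-silyl carbamate 18 (not isolated)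
Conditions: TBSOTf (1.1 equiv), TMEDA (1.1 equiv), Et2O, 0 °C → rt; n-BuLi (2.2 equiv), TMEDA (2 equiv), −78 °C; Me3SiCl (3 equiv), −78 °C → rt; aq. NaHSO4
Reagents that add atoms: chlorotrimethylsilane, C[Si](C)(C)Cl
Why: After in situ N-silylation the O-aryl carbamate, which outranks methoxy as a directing group, steers lithiation (directed ortho-metalation) to the position between itself and a methoxy group, the two such positions being equivalent by symmetry, and the aryllithium is trapped by Me3SiCl before the N-silyl group is lost on mildly acidic work-up.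

Step 9
Reactants: 19 3,5-dimethoxy-2-(trimethylsilyl)phenyl N-isopropylcarbamate
Product: 21 3,5-dimethoxy-2-(trimethylsilyl)phenyl trifluoromethanesulfonate, via silyl phenol 20 (not isolated)
Conditions: DBU (1.5 equiv), Et2NH (1.2 equiv), MeCN, 40 °C; then PhNTf2 (1.5 equiv), rt
Reagents that add atoms: N-phenylbis(trifluoromethanesulfonimide), O=S(=O)(N(c1ccccc1)S(=O)(=O)C(F)(F)F)C(F)(F)F
Why: DBU triggers E1cB loss of isopropyl isocyanate from the carbamate, diethylamine traps the isocyanate as a urea, and the liberated phenoxide is sulfonylated in the same flask by PhNTf2 (triflation).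

Step 10
Reactants: 13 (3S)-3-[2-geranyl-4-methoxy-3-(methoxymethoxy)phenyl]-3-hydroxy-N-methoxy-N-methylpropanamide; 21 3,5-dimethoxy-2-(trimethylsilyl)phenyl trifluoromethanesulfonate
Product: 25 (2S)-2-[2-geranyl-4-methoxy-3-(methoxymethoxy)phenyl]-5,7-dimethoxychroman-4-one, via sodium alkoxide 22 (not isolated), via aryne 23 (not isolated), via tetrahedral adduct 24 (not isolated)
Conditions: NaH (1.05 equiv), THF, 0 °C; then CsF (3 equiv), 18-crown-6 (3 equiv), 21 (1.6 equiv, added over 2 h), THF, −20 °C → rt; sat. aq. NH4Cl, 0 °C
Reagents that add atoms: none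
Why: Proposed new method: fluoride removes the silyl group of 21 and triflate leaves to give aryne 23, the preformed alkoxide 22 adds through oxygen to the aryne carbon remote from the flanking methoxy group (the future C8a), and the aryl anion thus placed at C4a, between the new ether oxygen and the C5 methoxy group, adds to the Weinreb amide carbonyl to give tetrahedral adduct 24, which collapses to the ketone only on aqueous quench. The closest known reaction types are the annulation of arynes with salicylate esters to xanthones and the O-arylation of aliphatic alcohols by arynes; the combination of an aliphatic alkoxide with a pendant acyl acceptor in one chromanone-forming event has no direct precedent. Ring C closes by 6-exo-trig attack of the aryl anion on the amide carbonyl, after the intermolecular O1–C8a bond has formed. No stereocentre is created and the C2–O bond of the alcohol is never broken, so the S configuration from step 6 is carried through; because 24 has no carbonyl group until work-up, C3 cannot be deprotonated and the base-induced opening to a chalcone that would racemise C2 is shut off. The step needs regioselective addition to an unsymmetrical aryne, which the inductive and distorting effect of the methoxy group next to the triple bond secures, and acylation of the aryl anion in preference to protonation, which full deprotonation of the alcohol in an aprotic medium secures. The electron-rich geranyl alkenes could intercept the aryne in an ene reaction, so 21 is added slowly to keep the aryne concentration low against the far more nucleophilic alkoxide.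

Step 11
Reactants: 25 (2S)-2-[2-geranyl-4-methoxy-3-(methoxymethoxy)phenyl]-5,7-dimethoxychroman-4-one
Product: 26 (2S)-2-[2-geranyl-4-methoxy-3-(methoxymethoxy)phenyl]-5-hydroxy-7-methoxychroman-4-one
Conditions: MgI2·OEt2 (3 equiv), toluene, 60 °C; cold 0.5 M HCl work-up
Reagents that add atoms: none
Why: Magnesium chelated between the C4 carbonyl and the C5 oxygen activates only that methyl ether for SN2 attack by iodide (chelation-controlled demethylation), so the C7 and C4' methyl ethers should survive, the acid-free medium spares C2 and the geranyl chain, and any loss of the MOM group would be harmless because it is removed next.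

Step 12
Reactants: 26 (2S)-2-[2-geranyl-4-methoxy-3-(methoxymethoxy)phenyl]-5-hydroxy-7-methoxychroman-4-one
Product: 27 (2S)-2-(2-geranyl-3-hydroxy-4-methoxyphenyl)-5-hydroxy-7-methoxychroman-4-one (CNP0130331.1)
Conditions: 2 M HCl, MeOH, 40 °C
Reagents that add atoms: none
Why: Acid-catalysed acetal cleavage (MOM removal) in methanol frees the C3' phenol under conditions mild enough that the phenol should not add across the geranyl double bond, and the hydrogen-bonded 5-hydroxy-4-ketone resists acid-induced opening at C2.

**Compound list**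

1 | isovanillin (3-hydroxy-4-methoxybenzaldehyde) | COc1ccc(C=O)cc1O | starting material
2 | 4-methoxy-3-(methoxymethoxy)benzaldehyde | COCOc1cc(C=O)ccc1OC | intermediate
3 | 4-(dimethoxymethyl)-1-methoxy-2-(methoxymethoxy)benzene | COCOc1cc(C(OC)OC)ccc1OC | intermediate
4 | geranyl bromide ((2E)-1-bromo-3,7-dimethylocta-2,6-diene) | BrC/C=C(\C)CCC=C(C)C | starting material
5 | [6-(dimethoxymethyl)-3-methoxy-2-(methoxymethoxy)phenyl]lithium (not isolated) | [Li]c1c(C(OC)OC)ccc(OC)c1OCOC | intermediate
6 | [6-(dimethoxymethyl)-3-methoxy-2-(methoxymethoxy)phenyl]copper (not isolated) | [Cu]c1c(C(OC)OC)ccc(OC)c1OCOC | intermediate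
7 | 1-(dimethoxymethyl)-2-geranyl-4-methoxy-3-(methoxymethoxy)benzene (not isolated) | COC(OC)c1ccc(OC)c(OCOC)c1C/C=C(\C)CCC=C(C)C | intermediate
8 | 2-geranyl-4-methoxy-3-(methoxymethoxy)benzaldehyde | O=Cc1ccc(OC)c(OCOC)c1C/C=C(\C)CCC=C(C)C | intermediate
9 | N-methoxy-N-methylacetamide | CC(=O)N(C)OC | starting material
10 | lithium enolate of N-methoxy-N-methylacetamide (not isolated) | C=C(O[Li])N(C)OC | intermediate
11 | rac-3-[2-geranyl-4-methoxy-3-(methoxymethoxy)phenyl]-3-hydroxy-N-methoxy-N-methylpropanamide | OC(CC(=O)N(C)OC)c1ccc(OC)c(OCOC)c1C/C=C(\C)CCC=C(C)C | intermediate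
12 | 3-[2-geranyl-4-methoxy-3-(methoxymethoxy)phenyl]-N-methoxy-N-methyl-3-oxopropanamide | O=C(CC(=O)N(C)OC)c1ccc(OC)c(OCOC)c1C/C=C(\C)CCC=C(C)C | intermediate
13 | (3S)-3-[2-geranyl-4-methoxy-3-(methoxymethoxy)phenyl]-3-hydroxy-N-methoxy-N-methylpropanamide | O[C@H](c1ccc(OC)c(OCOC)c1C/C=C(\C)CCC=C(C)C)CC(=O)N(C)OC | intermediate
14 | 3,5-dimethoxyphenol | COc1cc(O)cc(OC)c1 | starting material
15 | 3,5-dimethoxyphenyl N-isopropylcarbamate | COc1cc(OC)cc(OC(=O)NC(C)C)c1 | intermediate
16 | 3,5-dimethoxyphenyl N-(tert-butyldimethylsilyl)-N-isopropylcarbamate (not isolated) | COc1cc(OC)cc(OC(=O)N(C(C)C)[Si](C)(C)C(C)(C)C)c1 | intermediate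
17 | 2-lithio derivative of 16 (lithium between the carbamate oxygen and a methoxy group; not isolated) | [Li]c1c(OC)cc(OC)cc1OC(=O)N(C(C)C)[Si](C)(C)C(C)(C)C | intermediate
18 | 3,5-dimethoxy-2-(trimethylsilyl)phenyl N-(tert-butyldimethylsilyl)-N-isopropylcarbamate (not isolated) | COc1cc(OC)c([Si](C)(C)C)c(OC(=O)N(C(C)C)[Si](C)(C)C(C)(C)C)c1 | intermediate
19 | 3,5-dimethoxy-2-(trimethylsilyl)phenyl N-isopropylcarbamate | COc1cc(OC)c([Si](C)(C)C)c(OC(=O)NC(C)C)c1 | intermediate
20 | 3,5-dimethoxy-2-(trimethylsilyl)phenol (not isolated) | COc1cc(OC)c([Si](C)(C)C)c(O)c1 | intermediate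
21 | 3,5-dimethoxy-2-(trimethylsilyl)phenyl trifluoromethanesulfonate | COc1cc(OC)c([Si](C)(C)C)c(OS(=O)(=O)C(F)(F)F)c1 | intermediate
22 | sodium (1S)-1-[2-geranyl-4-methoxy-3-(methoxymethoxy)phenyl]-3-[methoxy(methyl)amino]-3-oxopropan-1-olate (not isolated) | [Na+].[O-][C@H](c1ccc(OC)c(OCOC)c1C/C=C(\C)CCC=C(C)C)CC(=O)N(C)OC | intermediate
23 | 3,5-dimethoxybenzyne (1,2-didehydro-3,5-dimethoxybenzene; not isolated) | COC1=CC(OC)=CC#C1 | intermediate
24 | sodium (2S)-2-[2-geranyl-4-methoxy-3-(methoxymethoxy)phenyl]-5,7-dimethoxy-4-[methoxy(methyl)amino]chroman-4-olate (tetrahedral adduct, either C4 epimer; not isolated) | [Na+].COc1cc(OC)c2c(c1)O[C@H](c1ccc(OC)c(OCOC)c1C/C=C(\C)CCC=C(C)C)CC2([O-])N(C)OC | intermediate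
25 | (2S)-2-[2-geranyl-4-methoxy-3-(methoxymethoxy)phenyl]-5,7-dimethoxychroman-4-one | COc1cc(OC)c2c(c1)O[C@H](c1ccc(OC)c(OCOC)c1C/C=C(\C)CCC=C(C)C)CC2=O | intermediate
26 | (2S)-2-[2-geranyl-4-methoxy-3-(methoxymethoxy)phenyl]-5-hydroxy-7-methoxychroman-4-one | COc1cc(O)c2c(c1)O[C@H](c1ccc(OC)c(OCOC)c1C/C=C(\C)CCC=C(C)C)CC2=O | intermediate
27 | (2S)-2-(2-geranyl-3-hydroxy-4-methoxyphenyl)-5-hydroxy-7-methoxychroman-4-one (CNP0130331.1) | COc1cc(O)c2c(c1)O[C@H](c1ccc(OC)c(O)c1C/C=C(\C)CCC=C(C)C)CC2=O | target

**Step count**

Total: 12 steps. Longest linear sequence: 9 steps (steps 1–6 and 10–12, from isovanillin); the silyl triflate branch (steps 7–9) joins at step 10.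

**Steps most likely to fail**

1. Step 10 (proposed new method). The aryl anion may be protonated before it reaches the amide, which would leave an open aryl ether. The aryne may also be consumed by an ene reaction with the geranyl alkenes or by fluoride, and the alkoxide may undergo retro-aldol cleavage. The fallback uses known chemistry and forms O1–C2 and C4–C4a in two separate steps. It sets out from 12 and 19 and comes back at 25. Keto amide 12 is reduced as in step 6 but with RuCl(p-cymene)[(R,R)-TsDPEN] to (3R)-3-[2-geranyl-4-methoxy-3-(methoxymethoxy)phenyl]-3-hydroxy-N-methoxy-N-methylpropanamide F1. Silyl carbamate 19 is ipso-iodinated (ICl, CH2Cl2, −78 → 0 °C) to 2-iodo-3,5-dimethoxyphenyl N-isopropylcarbamate F2, and the carbamate is cleaved (DBU, Et2NH, MeCN, 40 °C) to 2-iodo-3,5-dimethoxyphenol F3. Mitsunobu etherification of F1 with F3 (PPh3, DIAD, toluene, 0 °C) inverts the carbinol centre and should give (3S)-3-[2-geranyl-4-methoxy-3-(methoxymethoxy)phenyl]-3-(2-iodo-3,5-dimethoxyphenoxy)-N-methoxy-N-methylpropanamide F4. Iodine–lithium exchange (n-BuLi, THF, −78 °C) then triggers a Parham cyclisation onto the Weinreb amide to the lithium tetrahedral adduct F5, which releases 25 on aqueous quench. The route resumes at step 11.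

2. Step 6. Hydride delivery to the ortho-substituted, partly enolised keto amide may be slow or poorly face-selective, and this step is the only source of chirality. The fallback is an auxiliary-controlled acetate aldol that sets out from aldehyde 8, bypasses 11 and 12, and comes back at 13. Doubly deprotonated (S)-2-hydroxy-1,2,2-triphenylethyl acetate (LiN(i-Pr)2, 2.2 equiv, THF; MgBr2; then 8 at −115 °C) should add to 8 to give (1S)-2-hydroxy-1,2,2-triphenylethyl (3S)-3-[2-geranyl-4-methoxy-3-(methoxymethoxy)phenyl]-3-hydroxypropanoate F6, purified as the major diastereomer. Aminolysis with MeNHOMe·HCl and i-PrMgCl (THF, −20 → 0 °C) converts F6 into 13 and returns the auxiliary diol.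

3. Step 3. Lithiation at the doubly flanked position may be incomplete or stray to another site, the arylcopper may attack the allylic bromide at its tertiary end, and part of the MOM group may be lost during acetal hydrolysis. The fallback replaces metalation by a cross-coupling; it sets out from 1 (with 4 for the tin reagent) and comes back at 8. Isovanillin 1 is brominated between the hydroxyl and formyl groups (Br2, NaOAc, Fe cat., AcOH) to 2-bromo-3-hydroxy-4-methoxybenzaldehyde F7, which is protected (MOMCl, i-Pr2NEt) as 2-bromo-4-methoxy-3-(methoxymethoxy)benzaldehyde F8. Geranyl bromide 4 is converted with Bu3SnLi (THF, −78 °C) into tributyl(geranyl)stannane F9. Stille coupling of F8 with F9 (Pd(PPh3)4 as the zerovalent palladium catalyst, LiCl, DMF, 80 °C) should give 8 without an acetal or an organolithium, and the route resumes at step 4.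

Further compounds
F1 | step 10 | (3R)-3-[2-geranyl-4-methoxy-3-(methoxymethoxy)phenyl]-3-hydroxy-N-methoxy-N-methylpropanamide | O[C@@H](c1ccc(OC)c(OCOC)c1C/C=C(\C)CCC=C(C)C)CC(=O)N(C)OC
F2 | step 10 | 2-iodo-3,5-dimethoxyphenyl N-isopropylcarbamate | COc1cc(OC)c(I)c(OC(=O)NC(C)C)c1
F3 | step 10 | 2-iodo-3,5-dimethoxyphenol | COc1cc(OC)c(I)c(O)c1
F4 | step 10 | (3S)-3-[2-geranyl-4-methoxy-3-(methoxymethoxy)phenyl]-3-(2-iodo-3,5-dimethoxyphenoxy)-N-methoxy-N-methylpropanamide | COc1cc(OC)c(I)c(O[C@H](c2ccc(OC)c(OCOC)c2C/C=C(\C)CCC=C(C)C)CC(=O)N(C)OC)c1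
F5 | step 10 | lithium (2S)-2-[2-geranyl-4-methoxy-3-(methoxymethoxy)phenyl]-5,7-dimethoxy-4-[methoxy(methyl)amino]chroman-4-olate (not isolated) | [Li+].COc1cc(OC)c2c(c1)O[C@H](c1ccc(OC)c(OCOC)c1C/C=C(\C)CCC=C(C)C)CC2([O-])N(C)OC
F6 | step 6 | (1S)-2-hydroxy-1,2,2-triphenylethyl (3S)-3-[2-geranyl-4-methoxy-3-(methoxymethoxy)phenyl]-3-hydroxypropanoate | O[C@H](c1ccc(OC)c(OCOC)c1C/C=C(\C)CCC=C(C)C)CC(=O)O[C@@H](c1ccccc1)C(O)(c1ccccc1)c1ccccc1
F7 | step 3 | 2-bromo-3-hydroxy-4-methoxybenzaldehyde | COc1ccc(C=O)c(Br)c1O
F8 | step 3 | 2-bromo-4-methoxy-3-(methoxymethoxy)benzaldehyde | COCOc1c(Br)c(C=O)ccc1OC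
F9 | step 3 | tributyl[(2E)-3,7-dimethylocta-2,6-dien-1-yl]stannane | CCCC[Sn](CCCC)(CCCC)C/C=C(\C)CCC=C(C)C
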